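The earlier runs and the new flask were generated by integration for an exercise, and the scatter is random.

At the last reading, 6.00 min, the south-west run still holds 83% of its starting material, although 1.1 M of reagent met 1 M of it. The bench habit of counting equivalents says that more than one equivalent should take the starting material away. Here that habit stops working: the readings barely move from 85%, within a scatter of 2 percentage points. We have no reading of the reagent, so we assume that whatever the starting material did not take went to the partner, which this run holds in the largest amount.

| flask | starting material | partner | reagent | remark | time |
|---|---|---|---|---|---|
| south-east | 1 M | 1.8 M | 0.74 M | run made earlier |  |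
| west | 1 M | 1.8 M | 1.7 M | run made earlier |  |
| south-west | 1 M | 2.7 M | 1.1 M | run made earlier |  |
| flask | 1.0 M | 1.80 M | 1.10 M |  | 10 min |

| run | time / min | open intermediate / % | target / % | starting material / % |
|---|---|---|---|---|
| south-east | 0.833 | 5 | 0 | 94 |
| south-east | 1.50 | 5 | 0 | 92 |
| south-east | 3.00 | 6 | 3 | 87 |
| south-east | 6.00 | 7 | 11 | 80 |
| west | 0.833 | 8 | 4 | 90 |
| west | 1.50 | 15 | 1 | 83 |
| west | 3.00 | 17 | 12 | 72 |
| west | 6.00 | 14 | 17 | 60 |
| south-west | 0.833 | 6 | 4 | 93 |
| south-west | 1.50 | 10 | 2 | 85 |
| south-west | 3.00 | 7 | 9 | 85 |
| south-west | 6.00 | 5 | 8 | 83 |

(readings scatter by 2 percentage points)

- when, up to 10 min, the flask holds most open intermediate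
- the amount of open intermediate, in percent of the starting material charged, at that time



Our reckoning treats the small loss of starting material as a correction to the reagent's main route:

reagent taken by starting material = 0.170 M

(reagent charged − that) / that × starting material / partner = 2.03

We call this the partner's preference, a selectivity factor: how many times faster partner takes reagent than starting material does at equal concentrations. It is read off scattered readings, and from it follows the share of reagent reaching starting material at the start:

share in the flask at the start = starting material / (starting material + preference × partner) = 0.215

The west run has the flask's starting material and partner charges, hence the same share at the start, so we scale its highest reading, 17%, by reagent: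

peak = 11.0%

With the partner charge equal, we also keep that reading's time, 3.00 min.

The forecast says 4 min and 10%, for a flask that “lies between the two” runs; our time is earlier and our amount higher.

The flask gives 11.6% at 3.20 min.

    starting material + reagent → open intermediate (k = 0.00160 M⁻¹ s⁻¹)
    reagent + partner → second intermediate (k = 0.00260 M⁻¹ s⁻¹)
    open intermediate + second intermediate → target (k = 0.0180 M⁻¹ s⁻¹)
    2 second intermediate → homo product (k = 0.0100 M⁻¹ s⁻¹)
    target → over-reaction product (k = 0.00120 s⁻¹)

Until 3.20 min the flask's reagent fell to 36.3% of its charge, at the start 2.9 times faster into second intermediate than into open intermediate, and target reached 6.56%. Afterwards second intermediate, 0.249 M at that time, went on forming target with open intermediate, which fell to 8.24% by 10.0 min. With 1.1 M of partner in a neighbour flask the share at the start becomes 0.310, which scales the peak to 15.9%, and that neighbour flask gives 15.7%.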